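**Strategy.** The route rests on cutting C3–C4 in ring C of each flavanone unit (C3''–C4'' likewise). This bond joins the CH2 beside the O1–C2(aryl) stereocentre to the ketone carbon on ring A, and at the enol-ether oxidation level it is a C3=C4 olefin. One double ring-closing metathesis of a bis(diene) therefore closes both pyran rings with loss of ethylene and delivers the diketone as its bis(silyl enol ether), so C2 and C2'' never meet base. The precursor is a diaryl ether carrying two (S)-1-arylallyl aryl ethers, each set by allylic etherification with [Ir(cod)Cl]2 and a chiral phosphoramidite using a different 2-hydroxyacetophenone, and two ortho α-silyloxyvinyl groups.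

Key step: step 14

Remark on design: C5 of unit 1 is carried as a benzyl ether, not as a second methyl ether, so that one neutral hydrogenolysis frees all four phenols and no Lewis acid touches the finished flavanones; the two arms are told apart by building arm 1 as an allylic alcohol before the diaryl ether is made and arm 2 as an ester after it.

Assumption on the ligand: L is O,O'-(1,1'-binaphthalene-2,2'-diyl) N,N-bis(1-phenylethyl)phosphoramidite, and its (Sa,Sc,Sc) enantiomer is taken to give the (S)-ether (the (Ra,Rc,Rc) enantiomer the (R)-ether); both are commercial, so the sense is checked on 11 before material is committed.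

Remark on numbering: where one reagent acts at several like sites in a single operation (steps 2, 14, 15, 16), the partly converted species belong to the same reaction and are not numbered.

**Step 1**
Reactants: 1 2',6'-dihydroxy-4'-methoxyacetophenone
Product: 2 2'-(benzyloxy)-6'-hydroxy-4'-methoxyacetophenone
Conditions: BnBr (1.05 equiv), K2CO3 (1.1 equiv), acetone, reflux
Reagents that add atoms: benzyl bromide, BrCc1ccccc1
Why: Williamson O-benzylation: with one equivalent of benzyl bromide the first phenol is alkylated and the remaining ortho-hydroxyl, held in a hydrogen bond to the acetyl carbonyl, is too poor a nucleophile to react further.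

**Step 2**
Reactants: 3 2',4',6'-trihydroxyacetophenone
Product: 4 2',4'-bis(benzyloxy)-6'-hydroxyacetophenone
Conditions: BnBr (2.1 equiv), K2CO3 (2.2 equiv), DMF, rt
Reagents that add atoms: benzyl bromide, BrCc1ccccc1
Why: Williamson O-benzylation of the para and one ortho hydroxyl; the last ortho-hydroxyl stays free for the same chelation reason, giving the phenol needed for unit 2.

**Step 3**
Reactants: 5 4-(benzyloxy)-3-hydroxybenzaldehyde
Product: 6 methyl (2E)-3-[4-(benzyloxy)-3-hydroxyphenyl]prop-2-enoate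
Conditions: Ph3P=CHCO2Me (1.2 equiv), toluene, 80 °C
Reagents that add atoms: methyl (triphenylphosphoranylidene)acetate, COC(=O)C=P(c1ccccc1)(c1ccccc1)c1ccccc1
Why: Wittig olefination with a stabilised ylide, which is E-selective, needs no base and therefore tolerates the free phenol.

**Step 4**
Reactants: 6 methyl (2E)-3-[4-(benzyloxy)-3-hydroxyphenyl]prop-2-enoate
Product: 7 (2E)-3-[4-(benzyloxy)-3-hydroxyphenyl]prop-2-en-1-ol
Conditions: i-Bu2AlH (3.5 equiv), toluene/THF, −78 → 0 °C; aq. potassium sodium tartrate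
Reagents that add atoms: none
Why: DIBAL-H reduces the conjugated ester in 1,2-fashion to the allylic alcohol (the phenol only consumes one hydride as its aluminium phenoxide), the standard route to hydroxycinnamyl alcohols.

**Step 5**
Reactants: 7 (2E)-3-[4-(benzyloxy)-3-hydroxyphenyl]prop-2-en-1-ol; 8 4-fluorobenzaldehyde
Product: 9 4-{2-(benzyloxy)-5-[(1E)-3-hydroxyprop-1-en-1-yl]phenoxy}benzaldehyde
Conditions: K2CO3 (1.5 equiv), DMF, 90 °C, Ar
Reagents that add atoms: none
Why: Nucleophilic aromatic substitution: carbonate deprotonates only the phenol, whose phenoxide displaces fluoride para to the activating formyl group, while the far less acidic allylic alcohol stays un-ionised.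

**Step 6**
Reactants: 9 4-{2-(benzyloxy)-5-[(1E)-3-hydroxyprop-1-en-1-yl]phenoxy}benzaldehyde
Product: 10 methyl (2E)-3-(4-{2-(benzyloxy)-5-[(1E)-3-hydroxyprop-1-en-1-yl]phenoxy}phenyl)prop-2-enoate
Conditions: Ph3P=CHCO2Me (1.2 equiv), toluene, 60 °C
Reagents that add atoms: methyl (triphenylphosphoranylidene)acetate, COC(=O)C=P(c1ccccc1)(c1ccccc1)c1ccccc1
Why: Wittig olefination of the aryl aldehyde with the same stabilised ylide; neutral conditions leave the free allylic alcohol alone and give the E-cinnamate, which is inert in steps 7 to 9 and so keeps the two arms distinct.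

**Step 7**
Reactants: 10 methyl (2E)-3-(4-{2-(benzyloxy)-5-[(1E)-3-hydroxyprop-1-en-1-yl]phenoxy}phenyl)prop-2-enoate
Product: 11 methyl (2E)-3-[4-(2-(benzyloxy)-5-{(1E)-3-[(methoxycarbonyl)oxy]prop-1-en-1-yl}phenoxy)phenyl]prop-2-enoate
Conditions: ClCO2Me (1.5 equiv), pyridine (3 equiv), CH2Cl2, 0 °C
Reagents that add atoms: methyl chloroformate, COC(=O)Cl
Why: Acylation of the primary allylic alcohol with a chloroformate installs the carbonate leaving group required for allyl–iridium formation.

**Step 8**
Reactants: 11 the arm 1 cinnamyl methyl carbonate; 2 2'-(benzyloxy)-6'-hydroxy-4'-methoxyacetophenone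
Product: 13 methyl (2E)-3-{4-[5-{(1S)-1-[2-acetyl-3-(benzyloxy)-5-methoxyphenoxy]prop-2-en-1-yl}-2-(benzyloxy)phenoxy]phenyl}prop-2-enoate, via sodium aryloxide 12 (not isolated)
Conditions: 2 (1.5 equiv), NaH (1.4 equiv), THF, 0 °C → rt; then 11, catalyst pre-formed from [Ir(cod)Cl]2 (2 mol%), (Sa,Sc,Sc)-L (4 mol%) and n-PrNH2 (THF, 50 °C, volatiles removed), THF, rt → 40 °C
Reagents that add atoms: none
Why: Asymmetric allylic etherification of an aryloxide with a linear cinnamyl carbonate: the cyclometalated iridium–phosphoramidite complex ionises the carbonate to an allyl complex and the aryloxide attacks the aryl-substituted terminus anti to the metal, so the branched ether forms and the ligand fixes the new C–O stereocentre as (S).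

**Step 9**
Reactants: 13 the arm 1 branched ether ketone
Product: 14 methyl (2E)-3-{4-[2-(benzyloxy)-5-{(1S)-1-[3-(benzyloxy)-2-(1-{[tert-butyl(dimethyl)silyl]oxy}ethenyl)-5-methoxyphenoxy]prop-2-en-1-yl}phenoxy]phenyl}prop-2-enoate
Conditions: TBSOTf (1.5 equiv), Et3N (3 equiv), CH2Cl2, 0 °C
Reagents that add atoms: tert-butyldimethylsilyl trifluoromethanesulfonate, CC(C)(C)[Si](C)(C)OS(=O)(=O)C(F)(F)F
Why: Soft enolisation of the aryl methyl ketone (silyl triflate activation, amine deprotonation) gives the silyl enol ether, which is the first metathesis partner and at the same time hides the ketone from the hydride of step 10; the amine-buffered medium spares the ionisable allylic ether.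

**Step 10**
Reactants: 14 the arm 1 silyl enol ether with the arm 2 methyl cinnamate
Product: 15 the corresponding arm 2 (2E)-allylic alcohol, (2E)-3-{4-[2-(benzyloxy)-5-{(1S)-1-[3-(benzyloxy)-2-(1-{[tert-butyl(dimethyl)silyl]oxy}ethenyl)-5-methoxyphenoxy]prop-2-en-1-yl}phenoxy]phenyl}prop-2-en-1-ol
Conditions: i-Bu2AlH (2.5 equiv), CH2Cl2, −78 °C; aq. potassium sodium tartrate
Reagents that add atoms: none
Why: DIBAL-H at low temperature reduces the cinnamate to the allylic alcohol, while silyl enol ether, aryl ethers and the terminal alkene do not react with the hydride.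

**Step 11**
Reactants: 15 the arm 2 allylic alcohol
Product: 16 the arm 2 cinnamyl methyl carbonate of 15
Conditions: ClCO2Me (1.5 equiv), pyridine (4 equiv), CH2Cl2, 0 °C
Reagents that add atoms: methyl chloroformate, COC(=O)Cl
Why: Chloroformate acylation of the new allylic alcohol in excess pyridine, which keeps the medium basic enough for the silyl enol ether.

**Step 12**
Reactants: 16 the arm 2 cinnamyl methyl carbonate; 4 2',4'-bis(benzyloxy)-6'-hydroxyacetophenone
Product: 18 the mono(silyl enol ether) mono-ketone in which arm 1 is as in 14 and arm 2 is a (1S)-1-[2-acetyl-3,5-bis(benzyloxy)phenoxy]prop-2-en-1-yl group, via sodium aryloxide 17 (not isolated)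
Conditions: 4 (1.5 equiv), NaH (1.4 equiv), THF, 0 °C → rt; then 16, catalyst pre-formed from [Ir(cod)Cl]2 (2 mol%), (Sa,Sc,Sc)-L (4 mol%) and n-PrNH2 (THF, 50 °C, volatiles removed), THF, rt → 40 °C
Reagents that add atoms: none
Why: Second asymmetric allylic etherification of the same type, now with the aryloxide that carries the ring A pattern of unit 2; the ligand again sets the new C–O stereocentre as (S), and the first branched ether, whose aryloxide is a poor leaving group, is not re-ionised.

**Step 13**
Reactants: 18 the mono(silyl enol ether) mono-ketone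
Product: 19 the bis(diene): 4-benzyloxy-3-(4-substituted phenoxy)phenyl core bearing two (1S)-1-(aryloxy)prop-2-en-1-yl groups, the aryl of arm 1 being 3-(benzyloxy)-5-methoxy-2-(1-silyloxyethenyl)phenyl and that of arm 2 3,5-bis(benzyloxy)-2-(1-silyloxyethenyl)phenyl (silyl = tert-butyldimethylsilyl)
Conditions: TBSOTf (2.0 equiv), Et3N (4 equiv), CH2Cl2, 0 °C
Reagents that add atoms: tert-butyldimethylsilyl trifluoromethanesulfonate, CC(C)(C)[Si](C)(C)OS(=O)(=O)C(F)(F)F
Why: Soft enolisation and O-silylation as in step 9 gives the second silyl enol ether and re-silylates any arm 1 ketone that methoxide set free in step 12.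

**Step 14**
Reactants: 19 the bis(diene)
Product: 20 the bis(4-silyloxy-2H-chromene): (2S)-5-(benzyloxy)-7-methoxy-4-(tert-butyldimethylsilyloxy)-2H-chromene joined at C2 to a 4-(benzyloxy)phenyl ring whose 3-oxygen carries the para-phenylene of a (2S)-5,7-bis(benzyloxy)-4-(tert-butyldimethylsilyloxy)-2H-chromen-2-yl unit
Conditions: second-generation Grubbs catalyst RuCl2(=CHPh)(H2IMes)(PCy3) (10 mol%, two portions), 1,4-benzoquinone (20 mol%), degassed toluene (2 mM), 70 °C, Ar sparge
Reagents that add atoms: none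
Why: The benzylidene of the catalyst exchanges onto each unhindered monosubstituted vinyl group, and the resulting alkylidene adds [2+2] to the neighbouring 1,1-disubstituted silyl enol ether with ruthenium on the CH2 carbon, so that cycloreversion forms C3=C4 (and C3''=C4'') and releases Ru=CH2, which leaves as ethylene. The closest known reactions are ring-closing metathesis of silyl enol ethers onto terminal olefins with RuCl2(=CHPh)(H2IMes)(PCy3) and the closure of 2-(allyloxy)styrenes to 2H-chromenes. Each ring C is closed as a six-membered ring by diene metathesis across the ortho-disposed O1–C8a–C4a tether, the new double bond lying inside the ring and conjugated with ring A. No stereocentre is created: C2 and C2'' come unchanged from steps 8 and 12, and benzoquinone intercepts ruthenium hydrides that could migrate the allyl-ether double bond and erase them. The step needs site selectivity (loading on vinyl, not on the enol ether, where a heteroatom-stabilised carbene would be a dead end) and ring closure in preference to cross-metathesis; the first is secured by the shielding of each enol ether between two ortho oxygen substituents, the second by the six-membered ortho tether, high dilution and the strain of any ring that would join the two arms.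

**Step 15**
Reactants: 20 the bis(4-silyloxy-2H-chromene)
Product: 21 (2S)-5-(benzyloxy)-2-[4-(benzyloxy)-3-{4-[(2S)-5,7-bis(benzyloxy)-4-oxo-3,4-dihydro-2H-chromen-2-yl]phenoxy}phenyl]-7-methoxy-2,3-dihydro-4H-chromen-4-one
Conditions: Bu4NF (2.5 equiv), AcOH (3 equiv), THF, 0 °C
Reagents that add atoms: none
Why: Fluoride cleaves each O–Si bond and acetic acid protonates the resulting enolate at C3 at once (buffered silyl enol ether cleavage), so the ketones appear without the free enolate that could open the pyranone by retro-oxa-Michael reaction and C2/C2'' stay (S).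

**Step 16**
Reactants: 21 the tetra-O-benzyl biflavanone
Product: 22 7-O-methyltetrahydroochnaflavone, (2S,2''S)
Conditions: H2 (1 atm), 10% Pd/C, EtOAc/MeOH (4:1), rt, stopped when the benzyl ethers are consumed
Reagents that add atoms: none
Why: Catalytic hydrogenolysis cleaves the four primary benzyl–oxygen bonds much faster than the ring-bound secondary C2–O1 ethers, the diaryl ether, the aryl ketones or the C7 methyl ether, and its neutral medium cannot epimerise the flavanone stereocentres.

**Compound list**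

1 | 2',6'-dihydroxy-4'-methoxyacetophenone | CC(=O)c1c(O)cc(OC)cc1O | starting material
2 | 2'-(benzyloxy)-6'-hydroxy-4'-methoxyacetophenone | CC(=O)c1c(O)cc(OC)cc1OCc1ccccc1 | intermediate
3 | 2',4',6'-trihydroxyacetophenone | CC(=O)c1c(O)cc(O)cc1O | starting material
4 | 2',4'-bis(benzyloxy)-6'-hydroxyacetophenone | CC(=O)c1c(O)cc(OCc2ccccc2)cc1OCc1ccccc1 | intermediate
5 | 4-(benzyloxy)-3-hydroxybenzaldehyde | O=Cc1ccc(OCc2ccccc2)c(O)c1 | starting material
6 | methyl (2E)-3-[4-(benzyloxy)-3-hydroxyphenyl]prop-2-enoate | COC(=O)/C=C/c1ccc(OCc2ccccc2)c(O)c1 | intermediate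
7 | (2E)-3-[4-(benzyloxy)-3-hydroxyphenyl]prop-2-en-1-ol | OC/C=C/c1ccc(OCc2ccccc2)c(O)c1 | intermediate
8 | 4-fluorobenzaldehyde | O=Cc1ccc(F)cc1 | starting material
9 | 4-{2-(benzyloxy)-5-[(1E)-3-hydroxyprop-1-en-1-yl]phenoxy}benzaldehyde | OC/C=C/c1ccc(OCc2ccccc2)c(Oc2ccc(C=O)cc2)c1 | intermediate
10 | methyl (2E)-3-(4-{2-(benzyloxy)-5-[(1E)-3-hydroxyprop-1-en-1-yl]phenoxy}phenyl)prop-2-enoate | OC/C=C/c1ccc(OCc2ccccc2)c(Oc2ccc(/C=C/C(=O)OC)cc2)c1 | intermediate
11 | methyl (2E)-3-[4-(2-(benzyloxy)-5-{(1E)-3-[(methoxycarbonyl)oxy]prop-1-en-1-yl}phenoxy)phenyl]prop-2-enoate | COC(=O)OC/C=C/c1ccc(OCc2ccccc2)c(Oc2ccc(/C=C/C(=O)OC)cc2)c1 | intermediate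
12 | sodium 2-acetyl-3-(benzyloxy)-5-methoxyphenolate | [Na+].CC(=O)c1c([O-])cc(OC)cc1OCc1ccccc1 | intermediate
13 | methyl (2E)-3-{4-[5-{(1S)-1-[2-acetyl-3-(benzyloxy)-5-methoxyphenoxy]prop-2-en-1-yl}-2-(benzyloxy)phenoxy]phenyl}prop-2-enoate | C=C[C@H](Oc1cc(OC)cc(OCc2ccccc2)c1C(C)=O)c1ccc(OCc2ccccc2)c(Oc2ccc(/C=C/C(=O)OC)cc2)c1 | intermediate
14 | tert-butyldimethylsilyl enol ether of 13 (acetyl replaced by 1-silyloxyethenyl), (S) | C=C[C@H](Oc1cc(OC)cc(OCc2ccccc2)c1C(=C)O[Si](C)(C)C(C)(C)C)c1ccc(OCc2ccccc2)c(Oc2ccc(/C=C/C(=O)OC)cc2)c1 | intermediate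
15 | arm 2 (2E)-allylic alcohol from 14 (CO2Me replaced by CH2OH), (S) | C=C[C@H](Oc1cc(OC)cc(OCc2ccccc2)c1C(=C)O[Si](C)(C)C(C)(C)C)c1ccc(OCc2ccccc2)c(Oc2ccc(/C=C/CO)cc2)c1 | intermediate
16 | methyl carbonate of 15, (S) | C=C[C@H](Oc1cc(OC)cc(OCc2ccccc2)c1C(=C)O[Si](C)(C)C(C)(C)C)c1ccc(OCc2ccccc2)c(Oc2ccc(/C=C/COC(=O)OC)cc2)c1 | intermediate
17 | sodium 2-acetyl-3,5-bis(benzyloxy)phenolate | [Na+].CC(=O)c1c([O-])cc(OCc2ccccc2)cc1OCc1ccccc1 | intermediate
18 | (S,S)-bis(branched allyl aryl ether), arm 1 as silyl enol ether, arm 2 as 2-acetyl-3,5-bis(benzyloxy)phenyl ether | C=C[C@H](Oc1cc(OC)cc(OCc2ccccc2)c1C(=C)O[Si](C)(C)C(C)(C)C)c1ccc(OCc2ccccc2)c(Oc2ccc([C@H](C=C)Oc3cc(OCc4ccccc4)cc(OCc4ccccc4)c3C(C)=O)cc2)c1 | intermediate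
19 | (S,S)-bis(branched allyl aryl ether) bis(tert-butyldimethylsilyl enol ether), the metathesis precursor | C=C[C@H](Oc1cc(OC)cc(OCc2ccccc2)c1C(=C)O[Si](C)(C)C(C)(C)C)c1ccc(OCc2ccccc2)c(Oc2ccc([C@H](C=C)Oc3cc(OCc4ccccc4)cc(OCc4ccccc4)c3C(=C)O[Si](C)(C)C(C)(C)C)cc2)c1 | intermediate
20 | (2S,2''S)-bis(4-silyloxy-2H-chromene), the enol ether of the protected biflavanone | COc1cc(OCc2ccccc2)c2c(c1)O[C@H](c1ccc(OCc3ccccc3)c(Oc3ccc([C@@H]4C=C(O[Si](C)(C)C(C)(C)C)c5c(OCc6ccccc6)cc(OCc6ccccc6)cc5O4)cc3)c1)C=C2O[Si](C)(C)C(C)(C)C | intermediate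
21 | (2S,2''S)-5,4',5'',7''-tetra-O-benzyl-7-O-methyltetrahydroochnaflavone | COc1cc(OCc2ccccc2)c2c(c1)O[C@H](c1ccc(OCc3ccccc3)c(Oc3ccc([C@@H]4CC(=O)c5c(OCc6ccccc6)cc(OCc6ccccc6)cc5O4)cc3)c1)CC2=O | intermediate
22 | 7-O-methyltetrahydroochnaflavone, (2S,2''S) | COc1cc(O)c2c(c1)O[C@H](c1ccc(O)c(Oc3ccc([C@@H]4CC(=O)c5c(O)cc(O)cc5O4)cc3)c1)CC2=O | target

**Totals.** 16 steps in all; longest linear sequence 14 steps (steps 3 to 16, from 5).

**Steps most likely to fail**

1. Step 14. The ruthenium carbene may fail to engage the shielded, electron-rich enol ethers, or be lost to allyl-ether isomerisation, so that closure stops at one ring or none. Fallback, from 19 back to 21, replaces the hindered enol ether by an unhindered styrene and brings in the C4 oxygen afterwards.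
   - Both enol ethers of 19 are cleaved (Bu4NF/AcOH, THF) to the diketone bis(allyl ether) F1.
   - NaBH4 (MeOH/THF) gives the bis(1-arylethanol) F2, whose carbinol epimers are of no consequence.
   - Burgess dehydration gives the bis(2-vinylaryl) ether F3.
   - RuCl2(=CHPh)(H2IMes)(PCy3), the second-generation Grubbs catalyst, in CH2Cl2 at 40 °C closes both rings by the well-established styrene/allyl ether metathesis to the bis(2-aryl-2H-chromene) F4.
   - Benzylic-selective hydroboration with catecholborane and [Rh(cod)2]BF4/dppb, then NaOH/H2O2, gives the bis(flavan-4-ol) F5.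
   - Dess–Martin oxidation returns to 21.

2. Step 8. The chelated, acyl-deactivated aryloxide may attack the allyl–iridium intermediate slowly or unselectively, giving linear ether or eroded enantiopurity. Fallback, from 10 back to 13, sets the stereocentre by epoxide chemistry.
   - Sharpless epoxidation of 10 (Ti(OiPr)4, L-(+)-diethyl tartrate, t-BuOOH, 4 Å sieves, CH2Cl2, −20 °C) gives the (2S,3S)-epoxy alcohol F6.
   - Sodium aryloxide 12 (DMF, 50 °C) opens it at the benzylic carbon with inversion, the regiochemistry known for phenoxide opening of 3-arylglycidols, to the (2S,3R)-3-aryloxy-1,2-diol F7.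
   - Thiocarbonyldiimidazole gives the cyclic thionocarbonate F8.
   - Corey–Winter fragmentation with 1,3-dimethyl-2-phenyl-1,3,2-diazaphospholidine (40 °C) removes both diol oxygens and leaves the terminal alkene, which is 13 with the (S) centre untouched.

3. Step 16. Hydrogenolysis may not stop at the four O-benzyl groups and may go on to cleave the benzylic C2–O1 and C2''–O1'' bonds or reduce a ketone. Fallback, from 21 directly to 22: BCl3 (excess) with pentamethylbenzene as benzyl-cation scavenger in CH2Cl2 at −78 °C, then MeOH quench. This removes the benzyl groups by a Lewis-acid pathway without hydrogen or a metal surface and leaves the unchelated C7 methyl ether; it makes no new compound (F0).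

**Further compounds**

F1 | step 14 | (S,S)-bis(branched allyl aryl ether) diketone (both silyl enol ethers of 19 replaced by acetyl) | C=C[C@H](Oc1cc(OC)cc(OCc2ccccc2)c1C(C)=O)c1ccc(OCc2ccccc2)c(Oc2ccc([C@H](C=C)Oc3cc(OCc4ccccc4)cc(OCc4ccccc4)c3C(C)=O)cc2)c1
F2 | step 14 | (S,S)-bis(branched allyl aryl ether) bis(1-hydroxyethyl) compound, carbinol centres as epimer mixture | C=C[C@H](Oc1cc(OC)cc(OCc2ccccc2)c1C(C)O)c1ccc(OCc2ccccc2)c(Oc2ccc([C@H](C=C)Oc3cc(OCc4ccccc4)cc(OCc4ccccc4)c3C(C)O)cc2)c1
F3 | step 14 | (S,S)-bis(branched allyl 2-vinylaryl ether) | C=C[C@H](Oc1cc(OC)cc(OCc2ccccc2)c1C=C)c1ccc(OCc2ccccc2)c(Oc2ccc([C@H](C=C)Oc3cc(OCc4ccccc4)cc(OCc4ccccc4)c3C=C)cc2)c1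
F4 | step 14 | (2S,2''S)-bis(2-aryl-2H-chromene) with the benzyl and methyl ethers of 21 | COc1cc(OCc2ccccc2)c2c(c1)O[C@H](c1ccc(OCc3ccccc3)c(Oc3ccc([C@@H]4C=Cc5c(OCc6ccccc6)cc(OCc6ccccc6)cc5O4)cc3)c1)C=C2
F5 | step 14 | (2S,2''S)-bis(flavan-4-ol), C4 and C4'' as epimer mixture | COc1cc(OCc2ccccc2)c2c(c1)O[C@H](c1ccc(OCc3ccccc3)c(Oc3ccc([C@@H]4CC(O)c5c(OCc6ccccc6)cc(OCc6ccccc6)cc5O4)cc3)c1)CC2O
F6 | step 8 | methyl (2E)-3-[4-(2-(benzyloxy)-5-[(2S,3S)-3-(hydroxymethyl)oxiran-2-yl]phenoxy)phenyl]prop-2-enoate | OC[C@@H]1O[C@H]1c1ccc(OCc2ccccc2)c(Oc2ccc(/C=C/C(=O)OC)cc2)c1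
F7 | step 8 | methyl (2E)-3-{4-[5-{(1R,2S)-1-[2-acetyl-3-(benzyloxy)-5-methoxyphenoxy]-2,3-dihydroxypropyl}-2-(benzyloxy)phenoxy]phenyl}prop-2-enoate | OC[C@H](O)[C@H](Oc1cc(OC)cc(OCc2ccccc2)c1C(C)=O)c1ccc(OCc2ccccc2)c(Oc2ccc(/C=C/C(=O)OC)cc2)c1
F8 | step 8 | cyclic thionocarbonate (2-thioxo-1,3-dioxolane) of the diol F7 | S=C1OC[C@H](O1)[C@H](Oc1cc(OC)cc(OCc2ccccc2)c1C(C)=O)c1ccc(OCc2ccccc2)c(Oc2ccc(/C=C/C(=O)OC)cc2)c1
F0 | step 16 | none | none
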